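**Retrosynthetic overview**

1. The dihydropyranone ring of the flavanone unit is closed last, by a catalytic asymmetric oxa-Michael addition of the C8a hydroxyl (future O1) to an alkylidene β-keto ester that sets C2; the acyl carbon on C4a comes from a Fries acetylation next to the one phenol oxygen of that ring that is MOM-protected rather than benzylated.
2. The strategy rests on ring A of the flavone unit (C4a''–C5''–C6''–C7''–C8''–C8a''), a resorcinol fused to the 4-pyranone along C4a''–C8a''. Its C5''–C6''–C7''–C8'' chain, oxygenated on C5'' and C7'', is an acetoacetyl unit standing on C8a'' of a pyranone that already contains O1'', C4''=O and the C2'' aryl group, so the ring is opened at C4a''–C5'' to an acylketene.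
3. The acylketene comes from a tert-butyl β-keto ester, made from a 2-benzyl-4-pyranone by lateral carboxylation and Masamune homologation; the hindered C6–C8'' biaryl bond is an ordinary aryl–CH2 bond until ring A of the flavone unit aromatizes.
4. The benzylpyranone comes from cyclodehydration of a 1,3,5-triketone (arylacetic ester plus aroylacetone dianion); the arylacetic ester comes from 2,4,6-trihydroxybenzaldehyde by 4-O-MOM protection, 2,6-di-O-benzylation and one-carbon homologation.
5. Ring order: pyranone ring of the flavone unit (step 8), ring A of the flavone unit (step 11), heterocycle of the flavanone unit (step 17).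

Key step: step 11

Assumption: the target string defines only C2 (S); the C6–C8'' axis has four ortho substituents and may be configurationally stable, but its sense is unspecified and is not controlled, so 21 and all later compounds are drawn without an axial descriptor.

**Step 1**
Reactants: 1 2,4,6-trihydroxybenzaldehyde
Product: 2 2,6-dihydroxy-4-(methoxymethoxy)benzaldehyde
Conditions: MOMCl (1.0 equiv), iPr2NEt (1.1 equiv), THF, 0 °C
Reagents that add atoms: chloromethyl methyl ether, COCCl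
Why: Williamson-type O-alkylation; the 4-OH is the most acidic hydroxyl (para to the formyl group) and the only one not held in a hydrogen bond to the aldehyde, so one equivalent of the chloromethyl ether should react there first.

**Step 2**
Reactants: 2 2,6-dihydroxy-4-(methoxymethoxy)benzaldehyde
Product: 3 2,6-bis(benzyloxy)-4-(methoxymethoxy)benzaldehyde
Conditions: BnBr (2.5 equiv), K2CO3, DMF, 60 °C
Reagents that add atoms: benzyl bromide, BrCc1ccccc1
Why: Williamson ether synthesis; with O4 capped, carbonate in warm DMF should benzylate both chelated ortho hydroxyls, and the MOM acetal is inert to base.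

**Step 3**
Reactants: 3 2,6-bis(benzyloxy)-4-(methoxymethoxy)benzaldehyde
Product: 5 2-[2,6-bis(benzyloxy)-4-(methoxymethoxy)phenyl]acetonitrile, via alkenylformamide 4 (not isolated)
Conditions: TosMIC, KOtBu, DME, −40 °C; then MeOH, reflux
Reagents that add atoms: tosylmethyl isocyanide, Cc1ccc(cc1)S(=O)(=O)C[N+]#[C-]
Why: van Leusen reductive cyanation; the TosMIC anion adds to the aldehyde, the oxazoline opens to the N-(1-tosylalkenyl)formamide, and methanolysis with loss of methyl formate and sulfinate leaves the nitrile one carbon longer under basic conditions that spare the MOM and benzyl ethers.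

**Step 4**
Reactants: 5 2-[2,6-bis(benzyloxy)-4-(methoxymethoxy)phenyl]acetonitrile
Product: 6 2-[2,6-bis(benzyloxy)-4-(methoxymethoxy)phenyl]acetic acid
Conditions: KOH, EtOH–H2O, reflux; then 1 M HCl, 0 °C
Reagents that add atoms: potassium hydroxide, [K+].[OH-]; water, O
Why: Base hydrolysis of a nitrile through the primary amide; the ethers and the acetal are inert to hydroxide, and the short cold acidification should leave the MOM group in place.

**Step 5**
Reactants: 6 2-[2,6-bis(benzyloxy)-4-(methoxymethoxy)phenyl]acetic acid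
Product: 7 methyl 2-[2,6-bis(benzyloxy)-4-(methoxymethoxy)phenyl]acetate
Conditions: MeI, K2CO3, DMF, rt
Reagents that add atoms: iodomethane, CI
Why: SN2 O-alkylation of the carboxylate gives the methyl ester needed as the Claisen acceptor.

**Step 6**
Reactants: 8 4'-(benzyloxy)acetophenone
Product: 9 1-[4-(benzyloxy)phenyl]butane-1,3-dione
Conditions: NaH, EtOAc, THF, reflux; then 1 M HCl
Reagents that add atoms: ethyl acetate, CCOC(C)=O
Why: Crossed Claisen condensation of the ketone enolate with ethyl acetate, driven by deprotonation of the β-diketone formed.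

**Step 7**
Reactants: 7 methyl 2-[2,6-bis(benzyloxy)-4-(methoxymethoxy)phenyl]acetate; 9 1-[4-(benzyloxy)phenyl]butane-1,3-dione
Product: 10 1-[2,6-bis(benzyloxy)-4-(methoxymethoxy)phenyl]-6-[4-(benzyloxy)phenyl]hexane-2,4,6-trione
Conditions: 9 (2.5 equiv), LiN(iPr)2 (5 equiv), THF, −78 to 0 °C; then 7, −78 to 0 °C; cold 1 M HCl to pH 4
Reagents that add atoms: none
Why: Harris-type Claisen acylation of a β-diketone dianion at its terminal carbanion; the dianion is used in excess because the more acidic triketone consumes one equivalent and because some ester is lost to enolization.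

**Step 8**
Reactants: 10 1-[2,6-bis(benzyloxy)-4-(methoxymethoxy)phenyl]-6-[4-(benzyloxy)phenyl]hexane-2,4,6-trione
Product: 11 2-[2,6-bis(benzyloxy)-4-(methoxymethoxy)benzyl]-6-[4-(benzyloxy)phenyl]-4H-pyran-4-one
Conditions: PPh3, CCl4, Et3N, THF, rt to 50 °C
Reagents that add atoms: none
Why: Appel-type cyclodehydration of the 1,3,5-triketone (one terminal enol is activated as an oxyphosphonium and displaced by the other terminal enol oxygen) closes the 4-pyranone ring of the flavone unit without the protic acid that would remove the MOM group.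

**Step 9**
Reactants: 11 2-[2,6-bis(benzyloxy)-4-(methoxymethoxy)benzyl]-6-[4-(benzyloxy)phenyl]-4H-pyran-4-one
Product: 12 2-[2,6-bis(benzyloxy)-4-(methoxymethoxy)phenyl]-2-{6-[4-(benzyloxy)phenyl]-4-oxo-4H-pyran-2-yl}acetic acid
Conditions: LiN(SiMe3)2 (1.3 equiv), THF, −78 °C; CO2 (g); cold 0.5 M HCl to pH 3; used crude
Reagents that add atoms: carbon dioxide, O=C=O
Why: Lateral (vinylogous) deprotonation of a 2-alkyl-4-pyranone at the CH2 activated by both the pyranone and the aryl ring, followed by carboxylation of the hindered carbanion with the smallest available electrophile.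

**Step 10**
Reactants: 12 2-[2,6-bis(benzyloxy)-4-(methoxymethoxy)phenyl]-2-{6-[4-(benzyloxy)phenyl]-4-oxo-4H-pyran-2-yl}acetic acid; 13 mono-tert-butyl malonate
Product: 15 tert-butyl 4-[2,6-bis(benzyloxy)-4-(methoxymethoxy)phenyl]-4-{6-[4-(benzyloxy)phenyl]-4-oxo-4H-pyran-2-yl}-3-oxobutanoate, via acyl imidazolide 14 (not isolated)
Conditions: CDI, THF, 0 °C to rt; then Mg(O2CCH2CO2tBu)2 (from 13 and Mg(OEt)2), THF, rt to 40 °C; cold 1 M HCl
Reagents that add atoms: 1,1'-carbonyldiimidazole, O=C(n1ccnc1)n1ccnc1 (its imidazolyl group is found in 14 only)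
Why: Masamune–Brooks homologation; the magnesium malonate enolate acylates on the imidazolide (or on the ketene it can form by elimination) and loses CO2, building the β-keto ester near neutrality at room temperature, where the acid should not yet decarboxylate.

**Step 11**
Reactants: 15 tert-butyl 4-[2,6-bis(benzyloxy)-4-(methoxymethoxy)phenyl]-4-{6-[4-(benzyloxy)phenyl]-4-oxo-4H-pyran-2-yl}-3-oxobutanoate
Product: 17 8-[2,6-bis(benzyloxy)-4-(methoxymethoxy)phenyl]-2-[4-(benzyloxy)phenyl]-5,7-dihydroxy-4H-chromen-4-one, via acylketene 16 (not isolated)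
Conditions: slow addition of 15 in toluene to refluxing xylenes (about 140 °C), final concentration about 2 mM, N2
Reagents that add atoms: none
Why: Proposed new method: heat expels tert-butanol from the β-keto ester through the usual six-centre transition state to give acylketene 16, whose ketone enolizes toward the doubly activated methine to a dienylketene O=C=CH–C(OH)=C(Ar)–C=CH in which the last double bond is the C2=C3 bond of the pyran-2-yl group (future C8a''=C4a''); a thermally allowed disrotatory six-electron electrocyclization then joins the ketene carbon (C5'') to that pyranone CH (C4a'') and the cyclohexadienone tautomerizes to the 5'',7''-dihydroxy arene, the same bond also being reachable by polar attack of the nucleophilic pyranone α-carbon on the ketene. The closest known reaction types are thermal generation and intramolecular capture of acylketenes from tert-butyl β-keto esters or dioxinones, and electrocyclization of dienylketenes to phenols (Danheiser-type benzannulation); neither has used a 4-pyranone C=C bond as the terminus. Ring A of the flavone unit closes as a six-membered carbocycle in a 6π-electrocyclic mode (in polar terms a 6-endo-dig attack on the ketene carbon), and no stereocentre is formed, the racemic methine becoming the sp2 carbon C8''. The step needs C–C closure onto the pyranone in preference to closure onto the aryl ring, capture by oxygen, or intermolecular ketene reactions: both ortho positions of the aryl ring carry benzyloxy groups so a naphthol-type closure cannot aromatize, the pyranone already fixes O1'' on C8a'' so only the 8''-aryl flavone can result, and slow addition into a large solvent volume keeps the ketene concentration too low for dimerization or O-acylation of product phenols.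

**Step 12**
Reactants: 17 8-[2,6-bis(benzyloxy)-4-(methoxymethoxy)phenyl]-2-[4-(benzyloxy)phenyl]-5,7-dihydroxy-4H-chromen-4-one
Product: 18 7-(benzyloxy)-8-[2,6-bis(benzyloxy)-4-(methoxymethoxy)phenyl]-2-[4-(benzyloxy)phenyl]-5-hydroxy-4H-chromen-4-one
Conditions: BnBr (1.1 equiv), K2CO3, acetone, reflux
Reagents that add atoms: benzyl bromide, BrCc1ccccc1
Why: Williamson ether synthesis; the 7''-OH is far more acidic and available than the 5''-OH, which is locked in a hydrogen bond to the C4'' carbonyl, so one equivalent of benzyl bromide should alkylate O7'' only.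

**Step 13**
Reactants: 18 7-(benzyloxy)-8-[2,6-bis(benzyloxy)-4-(methoxymethoxy)phenyl]-2-[4-(benzyloxy)phenyl]-5-hydroxy-4H-chromen-4-one
Product: 19 7-(benzyloxy)-8-[2,6-bis(benzyloxy)-4-hydroxyphenyl]-2-[4-(benzyloxy)phenyl]-5-hydroxy-4H-chromen-4-one
Conditions: HCl (2 M in MeOH), MeOH–THF, 45 °C
Reagents that add atoms: none
Why: Acid-catalysed acetal exchange with methanol removes the MOM group; aryl benzyl ethers and the flavone are stable to dilute HCl in warm methanol.

**Step 14**
Reactants: 19 7-(benzyloxy)-8-[2,6-bis(benzyloxy)-4-hydroxyphenyl]-2-[4-(benzyloxy)phenyl]-5-hydroxy-4H-chromen-4-one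
Product: 21 8-[3-acetyl-2,6-bis(benzyloxy)-4-hydroxyphenyl]-7-(benzyloxy)-2-[4-(benzyloxy)phenyl]-5-hydroxy-4H-chromen-4-one, via aryl acetate 20 (not isolated)
Conditions: Ac2O (1.5 equiv), BF3·OEt2 (3 equiv), CH2Cl2, 0 °C to rt; then aq. NaOAc, EtOH, 60 °C
Reagents that add atoms: acetic anhydride, CC(=O)OC(C)=O
Why: O-acetylation then BF3-mediated Fries rearrangement (Friedel–Crafts C-acylation) ortho to the free hydroxyl of the phloroglucinol-type ring, by far the most nucleophilic arene present; the two ortho positions are equivalent, the product is held as an O–BF2–O chelate with the new carbonyl (which keeps the Lewis acid away from the neighbouring benzyl ether), and the 5''-OH is masked as its own BF2 chelate until the acetate work-up.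

**Step 15**
Reactants: 21 8-[3-acetyl-2,6-bis(benzyloxy)-4-hydroxyphenyl]-7-(benzyloxy)-2-[4-(benzyloxy)phenyl]-5-hydroxy-4H-chromen-4-one
Product: 22 tert-butyl 3-[2,4-bis(benzyloxy)-3-{7-(benzyloxy)-2-[4-(benzyloxy)phenyl]-5-hydroxy-4-oxo-4H-chromen-8-yl}-6-hydroxyphenyl]-3-oxopropanoate
Conditions: LiN(SiMe3)2 (4.5 equiv), THF, −78 to −20 °C; Boc2O (1.1 equiv), −78 to 0 °C; cold 1 M HCl
Reagents that add atoms: di-tert-butyl dicarbonate, CC(C)(C)OC(=O)OC(=O)OC(C)(C)C
Why: Claisen-type C-acylation of the lithium polyanion of an ortho-hydroxyacetophenone (both phenols, then the methyl ketone, are deprotonated) with Boc2O; any carbonate formed on the adjacent phenoxide should be carried to carbon by a Baker–Venkataraman-type acyl shift under the excess base.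

**Step 16**
Reactants: 22 tert-butyl 3-[2,4-bis(benzyloxy)-3-{7-(benzyloxy)-2-[4-(benzyloxy)phenyl]-5-hydroxy-4-oxo-4H-chromen-8-yl}-6-hydroxyphenyl]-3-oxopropanoate; 23 4-(benzyloxy)benzaldehyde
Product: 24 tert-butyl 2-[2,4-bis(benzyloxy)-3-{7-(benzyloxy)-2-[4-(benzyloxy)phenyl]-5-hydroxy-4-oxo-4H-chromen-8-yl}-6-hydroxybenzoyl]-3-[4-(benzyloxy)phenyl]prop-2-enoate (E/Z mixture)
Conditions: piperidine (cat.), AcOH (cat.), 4 Å molecular sieves, toluene, rt
Reagents that add atoms: none
Why: Knoevenagel condensation of the β-keto ester with the aryl aldehyde under piperidinium acetate catalysis, run at room temperature to keep the chelated phenol from adding to the new alkene before the chiral catalyst is present.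

**Step 17**
Reactants: 24 tert-butyl 2-[2,4-bis(benzyloxy)-3-{7-(benzyloxy)-2-[4-(benzyloxy)phenyl]-5-hydroxy-4-oxo-4H-chromen-8-yl}-6-hydroxybenzoyl]-3-[4-(benzyloxy)phenyl]prop-2-enoate
Product: 26 (2S)-5,7-bis(benzyloxy)-6-{7-(benzyloxy)-2-[4-(benzyloxy)phenyl]-5-hydroxy-4-oxo-4H-chromen-8-yl}-2-[4-(benzyloxy)phenyl]chroman-4-one, via flavanone-3-carboxylate 25 (not isolated)
Conditions: 9-epi-aminoquinidine-derived 3,5-bis(trifluoromethyl)phenyl thiourea (15 mol %), toluene, −25 °C; then TsOH·H2O (cat.), toluene, 80 °C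
Reagents that add atoms: none
Why: Intramolecular oxa-Michael addition under a bifunctional cinchona thiourea, in which the thiourea binds the β-keto ester and the quinuclidine delivers the phenol O–H, so the catalyst decides which alkene face is attacked and sets C2 as S (the quinine-derived pseudoenantiomer gives the mirror-image induction and is substituted if a model cyclization to tri-O-benzylnaringenin calls for it); TsOH then cleaves the tert-butyl ester and the β-keto acid decarboxylates without touching C2.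

**Step 18**
Reactants: 26 (2S)-5,7-bis(benzyloxy)-6-{7-(benzyloxy)-2-[4-(benzyloxy)phenyl]-5-hydroxy-4-oxo-4H-chromen-8-yl}-2-[4-(benzyloxy)phenyl]chroman-4-one
Product: 27 (2S)-6-[5,7-dihydroxy-2-(4-hydroxyphenyl)-4-oxo-4H-chromen-8-yl]-5,7-dihydroxy-2-(4-hydroxyphenyl)chroman-4-one
Conditions: H2 (1 atm), Pd/C (10 %), EtOAc–MeOH, rt
Reagents that add atoms: none
Why: Catalytic hydrogenolysis of the five aryl benzyl ethers under neutral conditions, which should leave the C2 stereocentre, both ketones and the flavone double bond untouched if stopped once debenzylation is complete.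

**Compound list**

1 | 2,4,6-trihydroxybenzaldehyde | O=Cc1c(O)cc(O)cc1O | starting material
2 | 2,6-dihydroxy-4-(methoxymethoxy)benzaldehyde | O=Cc1c(O)cc(OCOC)cc1O | intermediate
3 | 2,6-bis(benzyloxy)-4-(methoxymethoxy)benzaldehyde | O=Cc1c(OCc2ccccc2)cc(OCOC)cc1OCc1ccccc1 | intermediate
4 | N-{2-[2,6-bis(benzyloxy)-4-(methoxymethoxy)phenyl]-1-tosylethenyl}formamide (geometry not defined) | O=CNC(=Cc1c(OCc2ccccc2)cc(OCOC)cc1OCc1ccccc1)S(=O)(=O)c1ccc(C)cc1 | intermediate (not isolated)
5 | 2-[2,6-bis(benzyloxy)-4-(methoxymethoxy)phenyl]acetonitrile | N#CCc1c(OCc2ccccc2)cc(OCOC)cc1OCc1ccccc1 | intermediate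
6 | 2-[2,6-bis(benzyloxy)-4-(methoxymethoxy)phenyl]acetic acid | OC(=O)Cc1c(OCc2ccccc2)cc(OCOC)cc1OCc1ccccc1 | intermediate
7 | methyl 2-[2,6-bis(benzyloxy)-4-(methoxymethoxy)phenyl]acetate | COC(=O)Cc1c(OCc2ccccc2)cc(OCOC)cc1OCc1ccccc1 | intermediate
8 | 4'-(benzyloxy)acetophenone | CC(=O)c1ccc(OCc2ccccc2)cc1 | starting material
9 | 1-[4-(benzyloxy)phenyl]butane-1,3-dione | CC(=O)CC(=O)c1ccc(OCc2ccccc2)cc1 | intermediate
10 | 1-[2,6-bis(benzyloxy)-4-(methoxymethoxy)phenyl]-6-[4-(benzyloxy)phenyl]hexane-2,4,6-trione | COCOc1cc(OCc2ccccc2)c(CC(=O)CC(=O)CC(=O)c2ccc(OCc3ccccc3)cc2)c(OCc2ccccc2)c1 | intermediate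
11 | 2-[2,6-bis(benzyloxy)-4-(methoxymethoxy)benzyl]-6-[4-(benzyloxy)phenyl]-4H-pyran-4-one | COCOc1cc(OCc2ccccc2)c(Cc2cc(=O)cc(-c3ccc(OCc4ccccc4)cc3)o2)c(OCc2ccccc2)c1 | intermediate
12 | 2-[2,6-bis(benzyloxy)-4-(methoxymethoxy)phenyl]-2-{6-[4-(benzyloxy)phenyl]-4-oxo-4H-pyran-2-yl}acetic acid (racemic) | COCOc1cc(OCc2ccccc2)c(C(C(O)=O)c2cc(=O)cc(-c3ccc(OCc4ccccc4)cc3)o2)c(OCc2ccccc2)c1 | intermediate
13 | mono-tert-butyl malonate | CC(C)(C)OC(=O)CC(O)=O | starting material
14 | 2-[2,6-bis(benzyloxy)-4-(methoxymethoxy)phenyl]-2-{6-[4-(benzyloxy)phenyl]-4-oxo-4H-pyran-2-yl}-1-(imidazol-1-yl)ethanone (racemic) | COCOc1cc(OCc2ccccc2)c(C(C(=O)n2ccnc2)c2cc(=O)cc(-c3ccc(OCc4ccccc4)cc3)o2)c(OCc2ccccc2)c1 | intermediate (not isolated)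
15 | tert-butyl 4-[2,6-bis(benzyloxy)-4-(methoxymethoxy)phenyl]-4-{6-[4-(benzyloxy)phenyl]-4-oxo-4H-pyran-2-yl}-3-oxobutanoate (racemic) | CC(C)(C)OC(=O)CC(=O)C(c1cc(=O)cc(-c2ccc(OCc3ccccc3)cc2)o1)c1c(OCc2ccccc2)cc(OCOC)cc1OCc1ccccc1 | intermediate
16 | 4-[2,6-bis(benzyloxy)-4-(methoxymethoxy)phenyl]-4-{6-[4-(benzyloxy)phenyl]-4-oxo-4H-pyran-2-yl}but-1-ene-1,3-dione (acylketene) | O=C=CC(=O)C(c1cc(=O)cc(-c2ccc(OCc3ccccc3)cc2)o1)c1c(OCc2ccccc2)cc(OCOC)cc1OCc1ccccc1 | intermediate (not isolated)
17 | 8-[2,6-bis(benzyloxy)-4-(methoxymethoxy)phenyl]-2-[4-(benzyloxy)phenyl]-5,7-dihydroxy-4H-chromen-4-one | O=c1cc(-c2ccc(OCc3ccccc3)cc2)oc2c(-c3c(OCc4ccccc4)cc(OCOC)cc3OCc3ccccc3)c(O)cc(O)c12 | intermediate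
18 | 7-(benzyloxy)-8-[2,6-bis(benzyloxy)-4-(methoxymethoxy)phenyl]-2-[4-(benzyloxy)phenyl]-5-hydroxy-4H-chromen-4-one | O=c1cc(-c2ccc(OCc3ccccc3)cc2)oc2c(-c3c(OCc4ccccc4)cc(OCOC)cc3OCc3ccccc3)c(OCc3ccccc3)cc(O)c12 | intermediate
19 | 7-(benzyloxy)-8-[2,6-bis(benzyloxy)-4-hydroxyphenyl]-2-[4-(benzyloxy)phenyl]-5-hydroxy-4H-chromen-4-one | O=c1cc(-c2ccc(OCc3ccccc3)cc2)oc2c(-c3c(OCc4ccccc4)cc(O)cc3OCc3ccccc3)c(OCc3ccccc3)cc(O)c12 | intermediate
20 | 3,5-bis(benzyloxy)-4-{7-(benzyloxy)-2-[4-(benzyloxy)phenyl]-5-hydroxy-4-oxo-4H-chromen-8-yl}phenyl acetate | O=c1cc(-c2ccc(OCc3ccccc3)cc2)oc2c(-c3c(OCc4ccccc4)cc(OC(C)=O)cc3OCc3ccccc3)c(OCc3ccccc3)cc(O)c12 | intermediate (not isolated)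
21 | 8-[3-acetyl-2,6-bis(benzyloxy)-4-hydroxyphenyl]-7-(benzyloxy)-2-[4-(benzyloxy)phenyl]-5-hydroxy-4H-chromen-4-one | O=c1cc(-c2ccc(OCc3ccccc3)cc2)oc2c(-c3c(OCc4ccccc4)cc(O)c(C(C)=O)c3OCc3ccccc3)c(OCc3ccccc3)cc(O)c12 | intermediate
22 | tert-butyl 3-[2,4-bis(benzyloxy)-3-{7-(benzyloxy)-2-[4-(benzyloxy)phenyl]-5-hydroxy-4-oxo-4H-chromen-8-yl}-6-hydroxyphenyl]-3-oxopropanoate | O=c1cc(-c2ccc(OCc3ccccc3)cc2)oc2c(-c3c(OCc4ccccc4)cc(O)c(C(=O)CC(=O)OC(C)(C)C)c3OCc3ccccc3)c(OCc3ccccc3)cc(O)c12 | intermediate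
23 | 4-(benzyloxy)benzaldehyde | O=Cc1ccc(OCc2ccccc2)cc1 | starting material
24 | tert-butyl 2-[2,4-bis(benzyloxy)-3-{7-(benzyloxy)-2-[4-(benzyloxy)phenyl]-5-hydroxy-4-oxo-4H-chromen-8-yl}-6-hydroxybenzoyl]-3-[4-(benzyloxy)phenyl]prop-2-enoate (E/Z mixture) | O=c1cc(-c2ccc(OCc3ccccc3)cc2)oc2c(-c3c(OCc4ccccc4)cc(O)c(C(=O)C(=Cc4ccc(OCc5ccccc5)cc4)C(=O)OC(C)(C)C)c3OCc3ccccc3)c(OCc3ccccc3)cc(O)c12 | intermediate
25 | tert-butyl (2S)-5,7-bis(benzyloxy)-6-{7-(benzyloxy)-2-[4-(benzyloxy)phenyl]-5-hydroxy-4-oxo-4H-chromen-8-yl}-2-[4-(benzyloxy)phenyl]-4-oxochromane-3-carboxylate (C3 epimerizable) | O=C1C(C(=O)OC(C)(C)C)[C@@H](c2ccc(OCc3ccccc3)cc2)Oc2cc(OCc3ccccc3)c(-c3c(OCc4ccccc4)cc(O)c4c(=O)cc(-c5ccc(OCc6ccccc6)cc5)oc34)c(OCc3ccccc3)c21 | intermediate (not isolated)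
26 | (2S)-5,7-bis(benzyloxy)-6-{7-(benzyloxy)-2-[4-(benzyloxy)phenyl]-5-hydroxy-4-oxo-4H-chromen-8-yl}-2-[4-(benzyloxy)phenyl]chroman-4-one | O=C1C[C@@H](c2ccc(OCc3ccccc3)cc2)Oc2cc(OCc3ccccc3)c(-c3c(OCc4ccccc4)cc(O)c4c(=O)cc(-c5ccc(OCc6ccccc6)cc5)oc34)c(OCc3ccccc3)c21 | intermediate
27 | (2S)-6-[5,7-dihydroxy-2-(4-hydroxyphenyl)-4-oxo-4H-chromen-8-yl]-5,7-dihydroxy-2-(4-hydroxyphenyl)chroman-4-one | O=C1C[C@@H](c2ccc(O)cc2)Oc2cc(O)c(-c3c(O)cc(O)c4c(=O)cc(-c5ccc(O)cc5)oc34)c(O)c21 | target

**Step count**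

Total: 18 steps. Longest linear sequence: 17 steps (steps 1–5 and 7–18); step 6 is a one-step side branch.

**Steps most likely to fail**

1. Step 11 (proposed new method). The acylketene may be lost to dimerization or to O-acylation of phenols already formed, or the enol may not reach the geometry needed for closure, so that the ketene reverts and the ester slowly degrades. The fallback is a Suzuki–Miyaura biaryl coupling on a preformed flavone; it sets out from 3 and comes back at 19. Baeyer–Villiger (Dakin-type) oxidation of 3 with mCPBA should give 2,6-bis(benzyloxy)-4-(methoxymethoxy)phenyl formate F1, and methanolysis (K2CO3, MeOH) 2,6-bis(benzyloxy)-4-(methoxymethoxy)phenol F2. Tf2O and pyridine then give the aryl triflate F3, and Miyaura borylation (B2pin2, PdCl2(dppf), KOAc, dioxane, 90 °C) the pinacol boronate F4. Separately, commercial apigenin is benzylated on O7 and O4' (BnBr, K2CO3, acetone) to 7,4'-di-O-benzylapigenin F5, the chelated 5-OH is capped (NaH, MOMCl, DMF) as the 5-O-MOM ether F6, and NIS in DMF iodinates C8, the position electrophiles take in 5,7-dialkoxyflavones, to give the 8-iodoflavone F7. Coupling of F4 with F7 (Pd(OAc)2, SPhos, K3PO4, toluene–water, 100 °C) should give the bis-MOM biaryl F8, and the conditions of step 13 remove both MOM groups to give 19.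

2. Step 10. Acid 12 or its imidazolide may lose CO2 before the C–C bond forms, or attack at the hindered and readily enolized acyl imidazolide may be too slow. The fallback makes the methine–acyl bond by direct acetylation and adds the ester carbon afterwards; it sets out from 11 and comes back at 15. Deprotonation of 11 with LiN(SiMe3)2 (2.2 equiv, THF, −78 °C) and C-acetylation with N-acetylimidazole should give the methyl ketone 1-[2,6-bis(benzyloxy)-4-(methoxymethoxy)phenyl]-1-{6-[4-(benzyloxy)phenyl]-4-oxo-4H-pyran-2-yl}propan-2-one F9. LiN(iPr)2 (3.2 equiv, −78 to −20 °C) then forms the dianion (methine first, methyl second), and Boc2O acylates the terminal carbanion to give 15.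

3. Step 17. Facial selectivity in the oxa-Michael addition may be poor on this hindered ortho,ortho'-disubstituted aroyl system, or uncatalysed ring closure during step 16 may already deliver racemic material. The fallback is a racemic synthesis with resolution; it sets out from 21 and comes back at 26. Claisen–Schmidt condensation of 21 with 23 (KOH, EtOH, rt) should give the (E)-2'-hydroxychalcone F10, NaOAc in refluxing EtOH closes it to the racemic flavanone F11, and preparative HPLC on a chiral stationary phase separates the (2S) compound 26 from its (2R) isomer.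

**Further compounds**

F1 | step 11 | 2,6-bis(benzyloxy)-4-(methoxymethoxy)phenyl formate | O=COc1c(OCc2ccccc2)cc(OCOC)cc1OCc1ccccc1
F2 | step 11 | 2,6-bis(benzyloxy)-4-(methoxymethoxy)phenol | Oc1c(OCc2ccccc2)cc(OCOC)cc1OCc1ccccc1
F3 | step 11 | 2,6-bis(benzyloxy)-4-(methoxymethoxy)phenyl trifluoromethanesulfonate | O=S(=O)(Oc1c(OCc2ccccc2)cc(OCOC)cc1OCc1ccccc1)C(F)(F)F
F4 | step 11 | 2-[2,6-bis(benzyloxy)-4-(methoxymethoxy)phenyl]-4,4,5,5-tetramethyl-1,3,2-dioxaborolane | CC1(C)OB(OC1(C)C)c1c(OCc2ccccc2)cc(OCOC)cc1OCc1ccccc1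
F5 | step 11 | 7-(benzyloxy)-2-[4-(benzyloxy)phenyl]-5-hydroxy-4H-chromen-4-one | O=c1cc(-c2ccc(OCc3ccccc3)cc2)oc2cc(OCc3ccccc3)cc(O)c12
F6 | step 11 | 7-(benzyloxy)-2-[4-(benzyloxy)phenyl]-5-(methoxymethoxy)-4H-chromen-4-one | O=c1cc(-c2ccc(OCc3ccccc3)cc2)oc2cc(OCc3ccccc3)cc(OCOC)c12
F7 | step 11 | 7-(benzyloxy)-2-[4-(benzyloxy)phenyl]-8-iodo-5-(methoxymethoxy)-4H-chromen-4-one | O=c1cc(-c2ccc(OCc3ccccc3)cc2)oc2c(I)c(OCc3ccccc3)cc(OCOC)c12
F8 | step 11 | 7-(benzyloxy)-8-[2,6-bis(benzyloxy)-4-(methoxymethoxy)phenyl]-2-[4-(benzyloxy)phenyl]-5-(methoxymethoxy)-4H-chromen-4-one | O=c1cc(-c2ccc(OCc3ccccc3)cc2)oc2c(-c3c(OCc4ccccc4)cc(OCOC)cc3OCc3ccccc3)c(OCc3ccccc3)cc(OCOC)c12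
F9 | step 10 | 1-[2,6-bis(benzyloxy)-4-(methoxymethoxy)phenyl]-1-{6-[4-(benzyloxy)phenyl]-4-oxo-4H-pyran-2-yl}propan-2-one (racemic) | CC(=O)C(c1cc(=O)cc(-c2ccc(OCc3ccccc3)cc2)o1)c1c(OCc2ccccc2)cc(OCOC)cc1OCc1ccccc1
F10 | step 17 | (E)-1-[2,4-bis(benzyloxy)-3-{7-(benzyloxy)-2-[4-(benzyloxy)phenyl]-5-hydroxy-4-oxo-4H-chromen-8-yl}-6-hydroxyphenyl]-3-[4-(benzyloxy)phenyl]prop-2-en-1-one | O=C(/C=C/c1ccc(OCc2ccccc2)cc1)c1c(O)cc(OCc2ccccc2)c(-c2c(OCc3ccccc3)cc(O)c3c(=O)cc(-c4ccc(OCc5ccccc5)cc4)oc23)c1OCc1ccccc1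
F11 | step 17 | racemic 5,7-bis(benzyloxy)-6-{7-(benzyloxy)-2-[4-(benzyloxy)phenyl]-5-hydroxy-4-oxo-4H-chromen-8-yl}-2-[4-(benzyloxy)phenyl]chroman-4-one | O=C1CC(c2ccc(OCc3ccccc3)cc2)Oc2cc(OCc3ccccc3)c(-c3c(OCc4ccccc4)cc(O)c4c(=O)cc(-c5ccc(OCc6ccccc6)cc5)oc34)c(OCc3ccccc3)c21
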